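**Plan**
- Locants (decalin numbering): C1 quaternary (Me, CH2Ar), C2 (CHMe), C3, C4, C4a (CH), C5 (=CH2), C6–C8, C8a quaternary (Me). Ring A = C4a/C5–C8/C8a; ring B = C8a/C1–C4/C4a.
- Retrosynthesis cuts C5=CH2 (back to a C5 ketone), the C2–H and C4a–H bonds (hydrogenation of C2=CH2 and C4=C4a) and the aryl ester (ArBr carbonylation); then, in one operation, C4a–C8a and C2–C3.
- Enabling feature: the C5 carbonyl (the future methylene carbon) makes C4a (α) and, through a C4a–C4=C3 vinyl unit, C3 (γ) the two ends of one silyl dienol ether. The methyls on C8a and C2 are the footprints of a C8a=CH2 alkene and a C2≡CH alkyne flanking quaternary C1.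
- Forward: the acyclic chain is built by dianion alkylation, asymmetric benzylation, methylenation, alkyne homologation and allylation; one gold-catalysed double cycloisomerisation then closes ring A (C4a–C8a) and ring B (C3–C2).
- Stereochemistry: C1 from an asymmetric phase-transfer benzylation; C8a by 1,2-induction from C1 in the key step (the least secure element); C4a and C2 by hydrogenation from the α face, which the axial C8a methyl leaves open.

Key step: step 13

Assumption: of the two pseudo-enantiomeric cinchona phase-transfer catalysts the salt used is the one that delivers (S)-7.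

Step 1
Reactants: 1 tert-butyl 2-methyl-3-oxobutanoate; 2 2-(2-bromoethyl)-1,3-dioxolane
Product: 3 tert-butyl 6-(1,3-dioxolan-2-yl)-2-methyl-3-oxohexanoate (racemic)
Conditions: NaH, THF, 0 °C; n-BuLi, −10 °C; then 2, 0 °C → rt; aq. NH4Cl
Reagents that add atoms: none
Why: γ-alkylation of the β-keto ester dianion, whose terminal carbanion is the more reactive site, joins C8 to C7 and carries C5 as a masked aldehyde.

Step 2
Reactants: 4 2-(benzyloxy)-5-bromobenzaldehyde
Product: 5 [2-(benzyloxy)-5-bromophenyl]methanol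
Conditions: NaBH4, MeOH, 0 °C
Reagents that add atoms: none
Why: borohydride reduction of the aldehyde leaves the aryl bromide and the benzyl ether untouched.

Step 3
Reactants: 5 [2-(benzyloxy)-5-bromophenyl]methanol
Product: 6 1-(benzyloxy)-4-bromo-2-(bromomethyl)benzene
Conditions: PBr3, CH2Cl2, 0 °C
Reagents that add atoms: phosphorus tribromide BrP(Br)Br
Why: the benzylic alcohol is converted into the bromide by substitution through its phosphite ester.

Step 4
Reactants: 3 tert-butyl 6-(1,3-dioxolan-2-yl)-2-methyl-3-oxohexanoate; 6 1-(benzyloxy)-4-bromo-2-(bromomethyl)benzene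
Product: 7 tert-butyl (2S)-2-{[2-(benzyloxy)-5-bromophenyl]methyl}-6-(1,3-dioxolan-2-yl)-2-methyl-3-oxohexanoate
Conditions: N-(9-anthracenylmethyl)-O-allylcinchoninium or -cinchonidinium bromide (10 mol %, pseudo-enantiomer chosen for the configuration of 7), CsOH·H2O, toluene, −40 °C
Reagents that add atoms: none
Why: in this asymmetric phase-transfer alkylation the enolate is benzylated at carbon inside a chiral ammonium ion pair that shields one face, which sets the quaternary stereocentre C1.

Step 5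
Reactants: 7 tert-butyl (2S)-2-{[2-(benzyloxy)-5-bromophenyl]methyl}-6-(1,3-dioxolan-2-yl)-2-methyl-3-oxohexanoate
Product: 8 tert-butyl (2S)-2-{[2-(benzyloxy)-5-bromophenyl]methyl}-6-(1,3-dioxolan-2-yl)-2-methyl-3-methylidenehexanoate
Conditions: Ph3PCH3Br, KOt-Bu, toluene, 0 → 80 °C
Reagents that add atoms: methyltriphenylphosphonium bromide C[P+](c1ccccc1)(c1ccccc1)c1ccccc1.[Br-]
Why: Wittig methylenation of the ketone, which cannot enolise toward the quaternary carbon, installs the C8a=CH2 alkene while the hindered tert-butyl ester is not attacked.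

Step 6
Reactants: 8 tert-butyl (2S)-2-{[2-(benzyloxy)-5-bromophenyl]methyl}-6-(1,3-dioxolan-2-yl)-2-methyl-3-methylidenehexanoate
Product: 9 (2S)-2-{[2-(benzyloxy)-5-bromophenyl]methyl}-6-(1,3-dioxolan-2-yl)-2-methyl-3-methylidenehexan-1-ol
Conditions: LiAlH4, Et2O, 0 °C → rt
Reagents that add atoms: none
Why: hydride reduction of the ester gives the neopentyl primary alcohol, and the alkene, acetal, aryl bromide and benzyl ether are inert at this temperature.

Step 7
Reactants: 9 (2S)-2-{[2-(benzyloxy)-5-bromophenyl]methyl}-6-(1,3-dioxolan-2-yl)-2-methyl-3-methylidenehexan-1-ol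
Product: 10 (2S)-2-{[2-(benzyloxy)-5-bromophenyl]methyl}-6-(1,3-dioxolan-2-yl)-2-methyl-3-methylidenehexanal
Conditions: Dess–Martin periodinane, NaHCO3, CH2Cl2, rt
Reagents that add atoms: none
Why: Dess–Martin oxidation gives the non-enolisable aldehyde without touching the alkene or the acetal.

Step 8
Reactants: 10 (2S)-2-{[2-(benzyloxy)-5-bromophenyl]methyl}-6-(1,3-dioxolan-2-yl)-2-methyl-3-methylidenehexanal
Product: 11 2-[(5S)-5-{[2-(benzyloxy)-5-bromophenyl]methyl}-5-methyl-4-methylidenehept-6-yn-1-yl]-1,3-dioxolane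
Conditions: dimethyl (1-diazo-2-oxopropyl)phosphonate, K2CO3, MeOH, rt
Reagents that add atoms: dimethyl (1-diazo-2-oxopropyl)phosphonate CC(=O)C(=[N+]=[N-])P(=O)(OC)OC
Why: Ohira–Bestmann (Seyferth–Gilbert) homologation turns the non-enolisable aldehyde into the terminal alkyne C2≡CH under mild base.

Step 9
Reactants: 11 2-[(5S)-5-{[2-(benzyloxy)-5-bromophenyl]methyl}-5-methyl-4-methylidenehept-6-yn-1-yl]-1,3-dioxolane
Product: 12 (6S)-6-{[2-(benzyloxy)-5-bromophenyl]methyl}-6-methyl-5-methylideneoct-7-ynal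
Conditions: pyridinium p-toluenesulfonate, acetone/H2O, 60 °C
Reagents that add atoms: water O
Why: mild acid-catalysed acetal hydrolysis unmasks the C5 aldehyde, and the buffered acid should not protonate the alkene.

Step 10
Reactants: 12 (6S)-6-{[2-(benzyloxy)-5-bromophenyl]methyl}-6-methyl-5-methylideneoct-7-ynal
Product: 13 (9S)-9-{[2-(benzyloxy)-5-bromophenyl]methyl}-9-methyl-8-methylideneundec-1-en-10-yn-4-ol (both C4 epimers)
Conditions: allylboronic acid pinacol ester, toluene, rt
Reagents that add atoms: allylboronic acid pinacol ester C=CCB1OC(C)(C)C(C)(C)O1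
Why: allylboration through a six-membered cyclic transition state adds the C4a–C4=C3 unit without touching the acidic alkyne C–H, and the new carbinol centre needs no control because it is oxidised next.

Step 11
Reactants: 13 (9S)-9-{[2-(benzyloxy)-5-bromophenyl]methyl}-9-methyl-8-methylideneundec-1-en-10-yn-4-ol
Product: 14 (9S)-9-{[2-(benzyloxy)-5-bromophenyl]methyl}-9-methyl-8-methylideneundec-1-en-10-yn-4-one
Conditions: Dess–Martin periodinane, NaHCO3, CH2Cl2, 0 °C
Reagents that add atoms: none
Why: buffered Dess–Martin oxidation gives the β,γ-unsaturated (allyl) ketone without base-induced conjugation.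

Step 12
Reactants: 14 (9S)-9-{[2-(benzyloxy)-5-bromophenyl]methyl}-9-methyl-8-methylideneundec-1-en-10-yn-4-one
Product: 15 tert-butyl{[(3Z,9S)-9-{[2-(benzyloxy)-5-bromophenyl]methyl}-9-methyl-8-methylideneundeca-1,3-dien-10-yn-4-yl]oxy}dimethylsilane
Conditions: TBSOTf, Et3N, CH2Cl2, −78 → 0 °C
Reagents that add atoms: tert-butyldimethylsilyl trifluoromethanesulfonate CC(C)(C)[Si](C)(C)OS(=O)(=O)C(F)(F)F
Why: soft enolisation removes the doubly activated proton at C4a (between carbonyl and vinyl), which should give the linear (Z)-silyl dienol ether regioselectively.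

Step 13
Reactants: 15 tert-butyl{[(3Z,9S)-9-{[2-(benzyloxy)-5-bromophenyl]methyl}-9-methyl-8-methylideneundeca-1,3-dien-10-yn-4-yl]oxy}dimethylsilane
Product: 17 (4aR,5R)-5-{[2-(benzyloxy)-5-bromophenyl]methyl}-4a,5-dimethyl-6-methylidene-3,4,4a,5,6,7-hexahydronaphthalen-1(2H)-one, via monocyclic silyl dienol ether 16 (not isolated)
Conditions: [(t-Bu)2(2-biphenylyl)P]Au(NCMe)SbF6 (5 mol %), 2,6-di-tert-butyl-4-methylpyridine (20 mol %), MeOH (1.5 equiv), toluene, 60 °C
Reagents that add atoms: none
Why: Proposed new method: the cationic monovalent gold catalyst should first activate the 1,1-disubstituted alkene so that C4a, the α-carbon of the dienol ether, adds to C8a in Markovnikov fashion; loss of the now doubly activated C4a proton restores a dienol ether (16) and protodeauration turns CH2–Au into the C8a methyl. The γ-carbon C3 of 16 then attacks the gold-bound alkyne, and protodeauration plus desilylation by MeOH leave the C2 exocyclic methylene and the C5 enone. The closest known reaction types are the gold-catalysed intramolecular hydroalkylation of unactivated alkenes by ketones and the gold-catalysed Conia-ene-type carbocyclisation of silyl enol ethers onto alkynes; running them as one α-then-γ sequence on a single dienol ether is new. Ring A closes 6-(enolendo)-exo-trig and ring B closes 6-exo-dig. The one new stereocentre, C8a, is controlled by 1,2-induction from C1: in the chair transition state the C1 unit is equatorial and its benzyl arm turns away from the incoming C4a, a preference expected to be modest. The step needs Markovnikov attack at the alkene (secured by the tertiary C8a and a six- versus seven-membered ring), α-before-γ order (no nucleophilic carbon can reach the alkyne in a normal ring until ring A exists) and C- not O-attack (secured by the silyl cap).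

Step 14
Reactants: 17 (4aR,5R)-5-{[2-(benzyloxy)-5-bromophenyl]methyl}-4a,5-dimethyl-6-methylidene-3,4,4a,5,6,7-hexahydronaphthalen-1(2H)-one
Product: 18 methyl 4-(benzyloxy)-3-{[(1R,8aR)-1,8a-dimethyl-2-methylidene-5-oxo-1,2,3,5,6,7,8,8a-octahydronaphthalen-1-yl]methyl}benzoate
Conditions: Pd(OAc)2 (5 mol %), 1,3-bis(diphenylphosphino)propane, CO (1 atm), MeOH, Et3N, DMF, 70 °C
Reagents that add atoms: carbon monoxide [C-]#[O+]; methanol CO
Why: palladium-catalysed methoxycarbonylation of the aryl bromide (oxidative addition, CO insertion, methanolysis) installs the methyl ester before the hydrogenation, which would otherwise remove the bromide.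

Step 15
Reactants: 18 methyl 4-(benzyloxy)-3-{[(1R,8aR)-1,8a-dimethyl-2-methylidene-5-oxo-1,2,3,5,6,7,8,8a-octahydronaphthalen-1-yl]methyl}benzoate
Product: 19 methyl 4-hydroxy-3-{[(1R,2S,4aR,8aS)-1,2,8a-trimethyl-5-oxodecahydronaphthalen-1-yl]methyl}benzoate
Conditions: H2 (1 atm), Pd/C, EtOAc, rt
Reagents that add atoms: none
Why: heterogeneous hydrogenation should deliver hydrogen to both C=C bonds from the α face, because the axial C8a methyl covers the β face of ring B, which sets C4a–H anti to that methyl (trans fusion) and the C2 methyl syn to it, and the same conditions cleave the benzyl ether by hydrogenolysis.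

Step 16
Reactants: 19 methyl 4-hydroxy-3-{[(1R,2S,4aR,8aS)-1,2,8a-trimethyl-5-oxodecahydronaphthalen-1-yl]methyl}benzoate
Product: 20 methyl 4-hydroxy-3-{[(1R,2S,4aS,8aS)-1,2,8a-trimethyl-5-methylidenedecahydronaphthalen-1-yl]methyl}benzoate
Conditions: Zn, CH2Br2, TiCl4, THF, 0 °C → rt
Reagents that add atoms: dibromomethane BrCBr
Why: Takai–Lombardo methylenation with the non-basic zinc–titanium methylene reagent should convert the ketone into the exocyclic alkene without epimerising C4a and leave the ester and phenol.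

**Compound list**
1 | tert-butyl 2-methyl-3-oxobutanoate | CC(=O)C(C)C(=O)OC(C)(C)C | starting material
2 | 2-(2-bromoethyl)-1,3-dioxolane | BrCCC1OCCO1 | starting material
3 | tert-butyl 6-(1,3-dioxolan-2-yl)-2-methyl-3-oxohexanoate (racemic) | CC(C(=O)OC(C)(C)C)C(=O)CCCC1OCCO1 | intermediate
4 | 2-(benzyloxy)-5-bromobenzaldehyde | O=Cc1cc(Br)ccc1OCc1ccccc1 | starting material
5 | [2-(benzyloxy)-5-bromophenyl]methanol | OCc1cc(Br)ccc1OCc1ccccc1 | intermediate
6 | 1-(benzyloxy)-4-bromo-2-(bromomethyl)benzene | BrCc1cc(Br)ccc1OCc1ccccc1 | intermediate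
7 | tert-butyl (2S)-2-{[2-(benzyloxy)-5-bromophenyl]methyl}-6-(1,3-dioxolan-2-yl)-2-methyl-3-oxohexanoate | CC(C)(C)OC(=O)[C@@](C)(Cc1cc(Br)ccc1OCc1ccccc1)C(=O)CCCC1OCCO1 | intermediate
8 | tert-butyl (2S)-2-{[2-(benzyloxy)-5-bromophenyl]methyl}-6-(1,3-dioxolan-2-yl)-2-methyl-3-methylidenehexanoate | CC(C)(C)OC(=O)[C@@](C)(Cc1cc(Br)ccc1OCc1ccccc1)C(=C)CCCC1OCCO1 | intermediate
9 | (2S)-2-{[2-(benzyloxy)-5-bromophenyl]methyl}-6-(1,3-dioxolan-2-yl)-2-methyl-3-methylidenehexan-1-ol | OC[C@@](C)(Cc1cc(Br)ccc1OCc1ccccc1)C(=C)CCCC1OCCO1 | intermediate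
10 | (2S)-2-{[2-(benzyloxy)-5-bromophenyl]methyl}-6-(1,3-dioxolan-2-yl)-2-methyl-3-methylidenehexanal | O=C[C@@](C)(Cc1cc(Br)ccc1OCc1ccccc1)C(=C)CCCC1OCCO1 | intermediate
11 | 2-[(5S)-5-{[2-(benzyloxy)-5-bromophenyl]methyl}-5-methyl-4-methylidenehept-6-yn-1-yl]-1,3-dioxolane | C#C[C@@](C)(Cc1cc(Br)ccc1OCc1ccccc1)C(=C)CCCC1OCCO1 | intermediate
12 | (6S)-6-{[2-(benzyloxy)-5-bromophenyl]methyl}-6-methyl-5-methylideneoct-7-ynal | C#C[C@@](C)(Cc1cc(Br)ccc1OCc1ccccc1)C(=C)CCCC=O | intermediate
13 | (9S)-9-{[2-(benzyloxy)-5-bromophenyl]methyl}-9-methyl-8-methylideneundec-1-en-10-yn-4-ol (both C4 epimers) | C#C[C@@](C)(Cc1cc(Br)ccc1OCc1ccccc1)C(=C)CCCC(O)CC=C | intermediate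
14 | (9S)-9-{[2-(benzyloxy)-5-bromophenyl]methyl}-9-methyl-8-methylideneundec-1-en-10-yn-4-one | C#C[C@@](C)(Cc1cc(Br)ccc1OCc1ccccc1)C(=C)CCCC(=O)CC=C | intermediate
15 | tert-butyl{[(3Z,9S)-9-{[2-(benzyloxy)-5-bromophenyl]methyl}-9-methyl-8-methylideneundeca-1,3-dien-10-yn-4-yl]oxy}dimethylsilane | C#C[C@@](C)(Cc1cc(Br)ccc1OCc1ccccc1)C(=C)CCC/C(O[Si](C)(C)C(C)(C)C)=C/C=C | intermediate
16 | tert-butyl({(3R)-3-[(2R)-1-[2-(benzyloxy)-5-bromophenyl]-2-methylbut-3-yn-2-yl]-2-ethenyl-3-methylcyclohex-1-en-1-yl}oxy)dimethylsilane | C#C[C@@](C)(Cc1cc(Br)ccc1OCc1ccccc1)[C@@]1(C)CCCC(O[Si](C)(C)C(C)(C)C)=C1C=C | intermediate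
17 | (4aR,5R)-5-{[2-(benzyloxy)-5-bromophenyl]methyl}-4a,5-dimethyl-6-methylidene-3,4,4a,5,6,7-hexahydronaphthalen-1(2H)-one | O=C1CCC[C@@]2(C)C1=CCC(=C)[C@@]2(C)Cc1cc(Br)ccc1OCc1ccccc1 | intermediate
18 | methyl 4-(benzyloxy)-3-{[(1R,8aR)-1,8a-dimethyl-2-methylidene-5-oxo-1,2,3,5,6,7,8,8a-octahydronaphthalen-1-yl]methyl}benzoate | O=C1CCC[C@@]2(C)C1=CCC(=C)[C@@]2(C)Cc1cc(C(=O)OC)ccc1OCc1ccccc1 | intermediate
19 | methyl 4-hydroxy-3-{[(1R,2S,4aR,8aS)-1,2,8a-trimethyl-5-oxodecahydronaphthalen-1-yl]methyl}benzoate | O=C1CCC[C@@]2(C)[C@H]1CC[C@H](C)[C@@]2(C)Cc1cc(C(=O)OC)ccc1O | intermediate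
20 | methyl 4-hydroxy-3-{[(1R,2S,4aS,8aS)-1,2,8a-trimethyl-5-methylidenedecahydronaphthalen-1-yl]methyl}benzoate | C=C1CCC[C@@]2(C)[C@H]1CC[C@H](C)[C@@]2(C)Cc1cc(C(=O)OC)ccc1O | target

**Step count and risks**
Total steps: 16. Longest linear sequence: 15 (steps 2–16, from compound 4).

Steps most likely to fail:

1. Step 13 (Proposed new method). What may go wrong: loss of the silyl group by protonolysis before the alkene is attacked, too slow engagement of the unactivated alkene, and poor facial selectivity at C8a from the weak 1,2-induction by C1. Fallback (stepwise, known reaction types): setting out from 15, stoichiometric Pd(OAc)2 in MeCN should close ring A in a Saegusa-type cyclisation of the silyl enol ether onto the unactivated alkene; the neopentyl C–Pd bond, which has no β-hydrogen, is cleaved with Et3SiH. This gives the vinyl ketone 2-ethenyl-3-methyl-3-{(2R)-1-[2-(benzyloxy)-5-bromophenyl]-2-methylbut-3-yn-2-yl}cyclohexan-1-one F1. TBSOTf/Et3N then gives the monocyclic dienol ether 16, now isolated, and Ph3PAuCl/AgBF4 in CH2Cl2/MeOH (gold-catalysed carbocyclisation of a silyl enol ether onto an alkyne) closes ring B, which comes back to the route at 17.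

2. Step 15. What may go wrong: delivery of hydrogen to C2=CH2 from the β face (poor facial selectivity next to the axial benzyl arm) or epimerisation at C4a once the enone is reduced. Fallback: setting out from 18, the benzyl ether is removed without hydrogen (BCl3, pentamethylbenzene, CH2Cl2, −78 °C) to give methyl 3-{[(1R,8aR)-1,8a-dimethyl-2-methylidene-5-oxo-1,2,3,5,6,7,8,8a-octahydronaphthalen-1-yl]methyl}-4-hydroxybenzoate F2. Homogeneous hydrogenation with [Ir(cod)(PCy3)(py)]PF6 under H2 in CH2Cl2 is then directed to the α face by the phenol on the α-oriented arm (for C2=CH2) and by the ketone (for C4=C4a), and comes back at 19.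

3. Step 4. What may go wrong: low enantioselectivity or competing O-alkylation in the ion-pair alkylation of an acyclic β-keto ester. Fallback: setting out from 3, condensation with tert-butyl L-valinate gives the chiral enamino ester tert-butyl (2Z)-3-{[(2S)-1-tert-butoxy-3-methyl-1-oxobutan-2-yl]amino}-6-(1,3-dioxolan-2-yl)-2-methylhex-2-enoate F3. Deprotonation with LiN(i-Pr)2 in toluene and alkylation with 6 give the α-quaternary imine tert-butyl (2S)-2-{[2-(benzyloxy)-5-bromophenyl]methyl}-3-{[(2S)-1-tert-butoxy-3-methyl-1-oxobutan-2-yl]imino}-6-(1,3-dioxolan-2-yl)-2-methylhexanoate F4, which is hydrolysed on work-up (aqueous AcOH) and comes back at 7. The D-auxiliary is used if the sense is opposite.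

**Further compounds**
F1 | step 13 | 2-ethenyl-3-methyl-3-{(2R)-1-[2-(benzyloxy)-5-bromophenyl]-2-methylbut-3-yn-2-yl}cyclohexan-1-one (ring quaternary carbon as in 16, C2–H anti to the ring methyl) | O=C1CCC[C@](C)([C@@](C)(C#C)Cc2cc(Br)ccc2OCc2ccccc2)[C@H]1C=C
F2 | step 15 | methyl 3-{[(1R,8aR)-1,8a-dimethyl-2-methylidene-5-oxo-1,2,3,5,6,7,8,8a-octahydronaphthalen-1-yl]methyl}-4-hydroxybenzoate | O=C1CCC[C@@]2(C)C1=CCC(=C)[C@@]2(C)Cc1cc(C(=O)OC)ccc1O
F3 | step 4 | tert-butyl (2Z)-3-{[(2S)-1-tert-butoxy-3-methyl-1-oxobutan-2-yl]amino}-6-(1,3-dioxolan-2-yl)-2-methylhex-2-enoate | CC(C)[C@H](N/C(CCCC1OCCO1)=C(/C)C(=O)OC(C)(C)C)C(=O)OC(C)(C)C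
F4 | step 4 | tert-butyl (2S)-2-{[2-(benzyloxy)-5-bromophenyl]methyl}-3-{[(2S)-1-tert-butoxy-3-methyl-1-oxobutan-2-yl]imino}-6-(1,3-dioxolan-2-yl)-2-methylhexanoate | CC(C)[C@H](N=C(CCCC1OCCO1)[C@](C)(Cc1cc(Br)ccc1OCc1ccccc1)C(=O)OC(C)(C)C)C(=O)OC(C)(C)C
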